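Everything rests on cutting the O1–C5 bond of the oxolane (O1, C2–C5). C5 is a benzylic ether carbon para to the oxygen of its guaiacyl ring, and its aryl lies trans to the C4 methyl, as expected when the C2 hydroxyl traps a para-quinone methide. The precursor is 1,4-diol 22, freed in the flask from aryl silyl ether 21: C2, C3 and C4 are set, C5 is a mixture, the only free phenol sits on the C5 ring, and the C2 ring carries the silyl-protected (1R,2R) side chain. In one operation hot alkali ionises C5 alone, closes the ring and fixes C5. The (1S,2S) side chain is then built on the liberated phenol.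

Key step: step 11

Remark: the oxolane is numbered O1, C2 (bears the ring with the (1R,2R) chain), C3, C4 (methyls), C5 (bears the second guaiacyl ring); the target is then (2S,3R,4R,5R).
Remark: ArL stands for 4-{[(1R,2R)-1-(3,4-dimethoxyphenyl)-1-(triisopropylsilyloxy)propan-2-yl]oxy}-3-methoxyphenyl.
Remark: 3,4-dimethoxyphenylmagnesium bromide (5, THF solution) and (−)-Ipc2BOMe (the enantiomer made from (+)-α-pinene) are assumed to be purchased.

Step 1
Reactants: 1 4-bromo-2-methoxyphenol; 2 ethyl (S)-lactate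
Product: 3 ethyl (2R)-2-(4-bromo-2-methoxyphenoxy)propanoate
Conditions: PPh3, DIAD, THF, 0 °C → rt
Reagents that add atoms: none
Why: Mitsunobu etherification, in which the phenoxide displaces the phosphonium-activated lactate oxygen by SN2 with inversion, so the (S)-lactate should give the (R)-aryloxy ester.

Step 2
Reactants: 3 ethyl (2R)-2-(4-bromo-2-methoxyphenoxy)propanoate
Product: 4 (2R)-2-(4-bromo-2-methoxyphenoxy)-N-methoxy-N-methylpropanamide
Conditions: MeNH(OMe)·HCl, i-PrMgCl, THF, −20 °C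
Reagents that add atoms: N,O-dimethylhydroxylamine hydrochloride, CNOC.Cl
Why: Weinreb amide formation by aminolysis of the ester with the chloromagnesium amide, run cold so that the α-aryloxy stereocentre is not enolised.

Step 3
Reactants: 4 (2R)-2-(4-bromo-2-methoxyphenoxy)-N-methoxy-N-methylpropanamide; 5 3,4-dimethoxyphenylmagnesium bromide
Product: 6 (2R)-2-(4-bromo-2-methoxyphenoxy)-1-(3,4-dimethoxyphenyl)propan-1-one
Conditions: THF, 0 °C; aq NH4Cl
Reagents that add atoms: none
Why: Weinreb ketone synthesis, in which the chelated tetrahedral magnesium adduct survives until work-up so that the aryl group adds only once, the aryl bromide being inert to an aryl Grignard reagent at 0 °C.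

Step 4
Reactants: 6 (2R)-2-(4-bromo-2-methoxyphenoxy)-1-(3,4-dimethoxyphenyl)propan-1-one
Product: 7 (1R,2R)-2-(4-bromo-2-methoxyphenoxy)-1-(3,4-dimethoxyphenyl)propan-1-ol
Conditions: polymer-supported borohydride (BH4− form of Amberlite IRA-400), MeOH, 0 °C → rt
Reagents that add atoms: none
Why: Felkin–Anh (polar) controlled hydride reduction: with a non-chelating counter-ion the aryloxy group stands anti to the incoming hydride, which passes the small hydrogen, so the (R)-ketone should give the threo (1R,2R) carbinol.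

Step 5
Reactants: 7 (1R,2R)-2-(4-bromo-2-methoxyphenoxy)-1-(3,4-dimethoxyphenyl)propan-1-ol
Product: 8 [(1R,2R)-2-(4-bromo-2-methoxyphenoxy)-1-(3,4-dimethoxyphenyl)propoxy]triisopropylsilane
Conditions: TIPSOTf, 2,6-lutidine, CH2Cl2, 0 °C → rt
Reagents that add atoms: triisopropylsilyl triflate, CC(C)[Si](OS(=O)(=O)C(F)(F)F)(C(C)C)C(C)C
Why: Silylation of the secondary carbinol with a silyl triflate and a hindered pyridine base; the triisopropylsilyl ether should survive organolithium and Grignard reagents and hot aqueous alkali, and still leave with fluoride at the end without acid.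

Step 6
Reactants: 8 [(1R,2R)-2-(4-bromo-2-methoxyphenoxy)-1-(3,4-dimethoxyphenyl)propoxy]triisopropylsilane
Product: 10 ArL-carbaldehyde (4-{[(1R,2R)-1-(3,4-dimethoxyphenyl)-1-(triisopropylsilyloxy)propan-2-yl]oxy}-3-methoxybenzaldehyde), via aryllithium 9 (not isolated)
Conditions: n-BuLi, THF, −78 °C; DMF, −78 → 0 °C; aq NH4Cl
Reagents that add atoms: N,N-dimethylformamide, CN(C)C=O
Why: Bromine–lithium exchange at −78 °C outruns any deprotonation and the aryllithium is formylated by DMF (Bouveault aldehyde synthesis), the aldehyde being released only on aqueous work-up.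

Step 7
Reactants: 10 ArL-carbaldehyde; 11 cis-2-butene
Product: 16 (1S,2R)-1-ArL-2-methylbut-3-en-1-ol, via (Z)-crotylpotassium 12 (not isolated), via methoxyborate 13 (not isolated), via (Z)-crotylborane 14 (not isolated), via borinate 15 (not isolated)
Conditions: 11, KOt-Bu, n-BuLi, THF, −78 → −45 °C; (−)-Ipc2BOMe, −78 °C; BF3·OEt2; 10, −78 °C; NaOH, H2O2, 0 °C → rt
Reagents that add atoms: none
Why: Brown asymmetric crotylboration through a closed chair (Zimmerman–Traxler) transition state: the Z-crotyl geometry should give the syn relationship (C2 aryl cis to C3 methyl in the ring), and the isopinocampheyl groups derived from (+)-α-pinene should direct the crotyl unit to the Si face of the aldehyde, giving the (1S,2R) alcohol that becomes C2 and C3.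

Step 8
Reactants: 16 (1S,2R)-1-ArL-2-methylbut-3-en-1-ol
Product: 18 lactol (2S,3R,4R)-2-ArL-3,4-dimethyloxolan-5-ol (both anomers), via hydroxy aldehyde 17 (not isolated)
Conditions: [Rh(CO)2(acac)] (2 mol %), Ph2POMe (10 mol %), 4 Å MS, CO/H2 (1:1, 40 bar), THF, 45 °C; then DBU (0.1 equiv), CH2Cl2, rt
Reagents that add atoms: carbon monoxide, [C-]#[O+]
Why: Hydroxyl-directed branched hydroformylation: Ph2POMe exchanges reversibly onto the homoallylic hydroxyl and the bound phosphinite steers rhodium hydride addition so that the formyl group enters at the internal alkene carbon, the γ-hydroxy aldehyde closes to the lactol, and C4 is set under thermodynamic control because DBU equilibrates the enolisable aldehyde α-carbon through the open form until its methyl lies trans to the C3 methyl.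

Step 9
Reactants: 1 4-bromo-2-methoxyphenol
Product: 19 tert-butyl(4-bromo-2-methoxyphenoxy)dimethylsilane
Conditions: TBSCl, imidazole, DMF, rt
Reagents that add atoms: tert-butyldimethylsilyl chloride, CC(C)(C)[Si](C)(C)Cl
Why: Standard imidazole-promoted silylation of a phenol; the aryl silyl ether tolerates Grignard formation and is later removed by hydroxide in the same flask as the ring closure.

Step 10
Reactants: 18 lactol (2S,3R,4R)-2-ArL-3,4-dimethyloxolan-5-ol; 19 tert-butyl(4-bromo-2-methoxyphenoxy)dimethylsilane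
Product: 21 (1S,2R,3R,4RS)-1-ArL-4-[4-(tert-butyldimethylsilyloxy)-3-methoxyphenyl]-2,3-dimethylbutane-1,4-diol, via aryl Grignard reagent 20 (not isolated)
Conditions: 19, Mg, I2 (cat.), THF, 40 °C; then 18 (0.3 equiv), 0 °C → rt; aq NH4Cl
Reagents that add atoms: none
Why: Grignard addition to a lactol: the first equivalent deprotonates the hemiacetal, which opens to the magnesium alkoxide of the hydroxy aldehyde and is arylated by the second; the new carbinol centre C5 is deliberately left uncontrolled because the next step makes it planar.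

Step 11
Reactants: 21 (1S,2R,3R,4RS)-1-ArL-4-[4-(tert-butyldimethylsilyloxy)-3-methoxyphenyl]-2,3-dimethylbutane-1,4-diol
Product: 24 (2S,3R,4R,5R)-2-ArL-5-(4-hydroxy-3-methoxyphenyl)-3,4-dimethyloxolane, via free-phenol diol 22 (not isolated), via quinone methide 23 (not isolated)
Conditions: NaOH (2 M aq), 1,4-dioxane, rt, then 90 °C, degassed, N2; aq NH4Cl
Reagents that add atoms: none
Why: Hydroxide first strips the aryl silyl group to give 22, whose C5-ring phenoxide expels the benzylic hydroxide in a vinylogous E1cB step to the para-quinone methide 23, and the C2 alkoxide then adds to the exocyclic carbon (intramolecular oxa-Michael addition), restoring the arene and forming O1–C5. The closest known reaction types are the alkaline generation of quinone methides from para-hydroxybenzyl alcohols and the trapping of para-quinone methides by pendant alcohols to give 2-aryl tetrahydrofurans. The oxolane closes in a 5-exo-trig mode. The new stereocentre C5 is controlled by the adjacent C4 methyl: both C5 epimers of 22 converge on the same planar 23, closure that places the aryl trans to the C4 methyl avoids eclipsing, and because the product still has a free para-phenol the addition is reversible, so the 4,5-trans isomer should accumulate. The step needs chemoselective ionisation of C5 with retention at C2 and in the side chain, which is secured because only the C5 ring carries a free phenoxide while the C2 carbinol and the silylated chain carbinol sit on O-alkylated rings that cannot form a quinone methide in base.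

Step 12
Reactants: 24 (2S,3R,4R,5R)-2-ArL-5-(4-hydroxy-3-methoxyphenyl)-3,4-dimethyloxolane; 25 ethyl (R)-lactate
Product: 26 ethyl (2S)-2-{4-[(2R,3R,4R,5S)-5-ArL-3,4-dimethyloxolan-2-yl]-2-methoxyphenoxy}propanoate
Conditions: PPh3, DIAD, THF, 0 °C → rt
Reagents that add atoms: none
Why: Mitsunobu etherification of the only free phenol under neutral conditions that cannot reopen the oxolane; SN2 displacement with inversion should turn the (R)-lactate into the (S)-aryloxy ester.

Step 13
Reactants: 26 ethyl (2S)-2-{4-[(2R,3R,4R,5S)-5-ArL-3,4-dimethyloxolan-2-yl]-2-methoxyphenoxy}propanoate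
Product: 27 (2S)-2-{4-[(2R,3R,4R,5S)-5-ArL-3,4-dimethyloxolan-2-yl]-2-methoxyphenoxy}-N-methoxy-N-methylpropanamide
Conditions: MeNH(OMe)·HCl, i-PrMgCl, THF, −20 °C
Reagents that add atoms: N,O-dimethylhydroxylamine hydrochloride, CNOC.Cl
Why: Weinreb amide formation with the chloromagnesium amide at −20 °C, as in step 2, which should leave the α-aryloxy centre, the silyl ether and the oxolane untouched.

Step 14
Reactants: 27 (2S)-2-{4-[(2R,3R,4R,5S)-5-ArL-3,4-dimethyloxolan-2-yl]-2-methoxyphenoxy}-N-methoxy-N-methylpropanamide; 5 3,4-dimethoxyphenylmagnesium bromide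
Product: 28 (2S)-2-{4-[(2R,3R,4R,5S)-5-ArL-3,4-dimethyloxolan-2-yl]-2-methoxyphenoxy}-1-(3,4-dimethoxyphenyl)propan-1-one
Conditions: THF, 0 °C; aq NH4Cl
Reagents that add atoms: none
Why: Weinreb ketone synthesis, the stable magnesium chelate allowing a single aryl addition and collapsing to the ketone only on work-up.

Step 15
Reactants: 28 (2S)-2-{4-[(2R,3R,4R,5S)-5-ArL-3,4-dimethyloxolan-2-yl]-2-methoxyphenoxy}-1-(3,4-dimethoxyphenyl)propan-1-one
Product: 29 (1S,2S)-2-{4-[(2R,3R,4R,5S)-5-ArL-3,4-dimethyloxolan-2-yl]-2-methoxyphenoxy}-1-(3,4-dimethoxyphenyl)propan-1-ol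
Conditions: polymer-supported borohydride (BH4− form of Amberlite IRA-400), MeOH, 0 °C → rt
Reagents that add atoms: none
Why: Felkin–Anh (polar) controlled reduction as in step 4: with the aryloxy substituent anti to the incoming, non-chelated hydride the (S)-ketone should give the threo (1S,2S) carbinol.

Step 16
Reactants: 29 (1S,2S)-2-{4-[(2R,3R,4R,5S)-5-ArL-3,4-dimethyloxolan-2-yl]-2-methoxyphenoxy}-1-(3,4-dimethoxyphenyl)propan-1-ol
Product: 30 target CNP0116650.16
Conditions: TBAF, THF, rt → 40 °C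
Reagents that add atoms: none
Why: Fluoride-mediated cleavage of the silyl ether under non-acidic conditions, which should spare the two electron-rich benzylic alcohols and the 2,5-diaryl oxolane that acid would ionise.

Compound list
1 | 4-bromo-2-methoxyphenol | COc1cc(Br)ccc1O | starting material
2 | ethyl (S)-lactate | CCOC(=O)[C@H](C)O | starting material
3 | ethyl (2R)-2-(4-bromo-2-methoxyphenoxy)propanoate | CCOC(=O)[C@@H](C)Oc1ccc(Br)cc1OC | intermediate
4 | (2R)-2-(4-bromo-2-methoxyphenoxy)-N-methoxy-N-methylpropanamide | CON(C)C(=O)[C@@H](C)Oc1ccc(Br)cc1OC | intermediate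
5 | 3,4-dimethoxyphenylmagnesium bromide | COc1ccc([Mg]Br)cc1OC | starting material
6 | (2R)-2-(4-bromo-2-methoxyphenoxy)-1-(3,4-dimethoxyphenyl)propan-1-one | COc1ccc(C(=O)[C@@H](C)Oc2ccc(Br)cc2OC)cc1OC | intermediate
7 | (1R,2R)-2-(4-bromo-2-methoxyphenoxy)-1-(3,4-dimethoxyphenyl)propan-1-ol | COc1ccc([C@@H](O)[C@@H](C)Oc2ccc(Br)cc2OC)cc1OC | intermediate
8 | [(1R,2R)-2-(4-bromo-2-methoxyphenoxy)-1-(3,4-dimethoxyphenyl)propoxy]triisopropylsilane | COc1ccc([C@@H](O[Si](C(C)C)(C(C)C)C(C)C)[C@@H](C)Oc2ccc(Br)cc2OC)cc1OC | intermediate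
9 | ArL-lithium (aryllithium from 8) | COc1ccc([C@@H](O[Si](C(C)C)(C(C)C)C(C)C)[C@@H](C)Oc2ccc([Li])cc2OC)cc1OC | intermediate
10 | ArL-carbaldehyde | COc1ccc([C@@H](O[Si](C(C)C)(C(C)C)C(C)C)[C@@H](C)Oc2ccc(C=O)cc2OC)cc1OC | intermediate
11 | cis-2-butene | C/C=C\C | starting material
12 | (Z)-crotylpotassium | C/C=C\C[K] | intermediate
13 | potassium (Z)-crotyl(methoxy)diisopinocampheylborate | [K+].C/C=C\C[B-](OC)([C@@H]1C[C@@H]2C[C@@H](C2(C)C)[C@H]1C)[C@@H]1C[C@@H]2C[C@@H](C2(C)C)[C@H]1C | intermediate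
14 | (Z)-crotyldiisopinocampheylborane | C/C=C\CB([C@@H]1C[C@@H]2C[C@@H](C2(C)C)[C@H]1C)[C@@H]1C[C@@H]2C[C@@H](C2(C)C)[C@H]1C | intermediate
15 | diisopinocampheylborinate of 16 | COc1ccc([C@@H](O[Si](C(C)C)(C(C)C)C(C)C)[C@@H](C)Oc2ccc([C@@H](OB([C@@H]3C[C@@H]4C[C@@H](C4(C)C)[C@H]3C)[C@@H]3C[C@@H]4C[C@@H](C4(C)C)[C@H]3C)[C@H](C)C=C)cc2OC)cc1OC | intermediate
16 | (1S,2R)-1-ArL-2-methylbut-3-en-1-ol | COc1ccc([C@@H](O[Si](C(C)C)(C(C)C)C(C)C)[C@@H](C)Oc2ccc([C@@H](O)[C@H](C)C=C)cc2OC)cc1OC | intermediate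
17 | (2R,3R,4S)-4-ArL-4-hydroxy-2,3-dimethylbutanal | COc1ccc([C@@H](O[Si](C(C)C)(C(C)C)C(C)C)[C@@H](C)Oc2ccc([C@@H](O)[C@H](C)[C@@H](C)C=O)cc2OC)cc1OC | intermediate
18 | lactol (2S,3R,4R)-2-ArL-3,4-dimethyloxolan-5-ol, both anomers | COc1ccc([C@@H](O[Si](C(C)C)(C(C)C)C(C)C)[C@@H](C)Oc2ccc([C@H]3OC(O)[C@H](C)[C@H]3C)cc2OC)cc1OC | intermediate
19 | tert-butyl(4-bromo-2-methoxyphenoxy)dimethylsilane | COc1cc(Br)ccc1O[Si](C)(C)C(C)(C)C | intermediate
20 | [4-(tert-butyldimethylsilyloxy)-3-methoxyphenyl]magnesium bromide | COc1cc([Mg]Br)ccc1O[Si](C)(C)C(C)(C)C | intermediate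
21 | (1S,2R,3R,4RS)-1-ArL-4-[4-(tert-butyldimethylsilyloxy)-3-methoxyphenyl]-2,3-dimethylbutane-1,4-diol | COc1ccc([C@@H](O[Si](C(C)C)(C(C)C)C(C)C)[C@@H](C)Oc2ccc([C@@H](O)[C@H](C)[C@@H](C)C(O)c3ccc(O[Si](C)(C)C(C)(C)C)c(OC)c3)cc2OC)cc1OC | intermediate
22 | (1S,2R,3R,4RS)-1-ArL-4-(4-hydroxy-3-methoxyphenyl)-2,3-dimethylbutane-1,4-diol | COc1ccc([C@@H](O[Si](C(C)C)(C(C)C)C(C)C)[C@@H](C)Oc2ccc([C@@H](O)[C@H](C)[C@@H](C)C(O)c3ccc(O)c(OC)c3)cc2OC)cc1OC | intermediate
23 | para-quinone methide from 22 (C5 exocyclic to a 3-methoxycyclohexa-2,5-dien-4-one; C2, C3, C4 as in 22) | COc1ccc([C@@H](O[Si](C(C)C)(C(C)C)C(C)C)[C@@H](C)Oc2ccc([C@@H](O)[C@H](C)[C@@H](C)C=C3C=CC(=O)C(OC)=C3)cc2OC)cc1OC | intermediate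
24 | (2S,3R,4R,5R)-2-ArL-5-(4-hydroxy-3-methoxyphenyl)-3,4-dimethyloxolane | COc1ccc([C@@H](O[Si](C(C)C)(C(C)C)C(C)C)[C@@H](C)Oc2ccc([C@H]3O[C@@H](c4ccc(O)c(OC)c4)[C@H](C)[C@H]3C)cc2OC)cc1OC | intermediate
25 | ethyl (R)-lactate | CCOC(=O)[C@@H](C)O | starting material
26 | ethyl (2S)-2-{4-[(2R,3R,4R,5S)-5-ArL-3,4-dimethyloxolan-2-yl]-2-methoxyphenoxy}propanoate | COc1ccc([C@@H](O[Si](C(C)C)(C(C)C)C(C)C)[C@@H](C)Oc2ccc([C@H]3O[C@@H](c4ccc(O[C@@H](C)C(=O)OCC)c(OC)c4)[C@H](C)[C@H]3C)cc2OC)cc1OC | intermediate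
27 | (2S)-2-{4-[(2R,3R,4R,5S)-5-ArL-3,4-dimethyloxolan-2-yl]-2-methoxyphenoxy}-N-methoxy-N-methylpropanamide | COc1ccc([C@@H](O[Si](C(C)C)(C(C)C)C(C)C)[C@@H](C)Oc2ccc([C@H]3O[C@@H](c4ccc(O[C@@H](C)C(=O)N(C)OC)c(OC)c4)[C@H](C)[C@H]3C)cc2OC)cc1OC | intermediate
28 | (2S)-2-{4-[(2R,3R,4R,5S)-5-ArL-3,4-dimethyloxolan-2-yl]-2-methoxyphenoxy}-1-(3,4-dimethoxyphenyl)propan-1-one | COc1ccc([C@@H](O[Si](C(C)C)(C(C)C)C(C)C)[C@@H](C)Oc2ccc([C@H]3O[C@@H](c4ccc(O[C@@H](C)C(=O)c5ccc(OC)c(OC)c5)c(OC)c4)[C@H](C)[C@H]3C)cc2OC)cc1OC | intermediate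
29 | (1S,2S)-2-{4-[(2R,3R,4R,5S)-5-ArL-3,4-dimethyloxolan-2-yl]-2-methoxyphenoxy}-1-(3,4-dimethoxyphenyl)propan-1-ol | COc1ccc([C@@H](O[Si](C(C)C)(C(C)C)C(C)C)[C@@H](C)Oc2ccc([C@H]3O[C@@H](c4ccc(O[C@@H](C)[C@@H](O)c5ccc(OC)c(OC)c5)c(OC)c4)[C@H](C)[C@H]3C)cc2OC)cc1OC | intermediate
30 | CNP0116650.16: (2S,3R,4R,5R)-oxolane with the (1R,2R)-1-(3,4-dimethoxyphenyl)-1-hydroxypropan-2-yloxy chain on the C2 guaiacyl ring and the (1S,2S) chain on the C5 guaiacyl ring | COc1ccc([C@@H](O)[C@@H](C)Oc2ccc([C@H]3O[C@@H](c4ccc(O[C@@H](C)[C@@H](O)c5ccc(OC)c(OC)c5)c(OC)c4)[C@H](C)[C@H]3C)cc2OC)cc1OC | target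

Total step count: 16. Longest linear sequence: 15 steps (steps 1–8 and 10–16); step 9 is a one-step side branch.

Steps most likely to fail

Step 11. Ionisation of C5 may be sluggish, or the quinone methide may tautomerise by loss of the C4 proton to a hydroxystyrene before the alkoxide closes, which would erase C4. The fallback forms the C5–aryl bond on a pre-formed ring instead of the O1–C5 bond. It sets out from lactol 18, which is acetylated (Ac2O, pyridine, DMAP, CH2Cl2) to the anomeric acetate F1. BF3·OEt2 with 2-methoxyphenol in CH2Cl2 at −78 °C should then generate the cyclic oxocarbenium ion, which the arene attacks para to its hydroxyl and anti to the C4 methyl (Friedel–Crafts C-arylation). This should give the 4,5-trans product and rejoins the route at 24.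

Step 8. Exchange of the directing phosphinite onto the hindered secondary alcohol may be incomplete, letting undirected linear hydroformylation compete, and the C4 centre may not settle fully trans. The fallback builds C4 and C5 stepwise from 16. Hydroboration (9-BBN, THF; NaOH, H2O2) should give the 1,4-diol F2. Oxidative lactonisation of the primary alcohol (TEMPO, PhI(OAc)2, CH2Cl2) should give the lactone F3. Enolate methylation (LiN(i-Pr)2, THF, −78 °C; MeI) should introduce the methyl anti to the neighbouring methyl and aryl, giving the dimethyl lactone F4. Half-reduction (i-Bu2AlH, CH2Cl2, −78 °C) returns to the route at lactol 18.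

Step 15. Facial discrimination in hydride delivery to the late ketone may be insufficient, leaving erythro alcohol in the product. The fallback replaces substrate control by catalyst control: Corey–Bakshi–Shibata reduction of 28 with the (S)-Me-CBS oxazaborolidine and BH3·SMe2 in THF at −20 °C. With the aryl group as the large substituent this should deliver hydride to the same face as the Felkin–Anh path and rejoin the route at 29; no new compound arises (F0). The same switch, with the (R)-catalyst, would serve step 4.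

Further compounds
F1 | step 11 | (2S,3R,4R)-2-ArL-3,4-dimethyloxolan-5-yl acetate, both anomers | COc1ccc([C@@H](O[Si](C(C)C)(C(C)C)C(C)C)[C@@H](C)Oc2ccc([C@H]3OC(OC(C)=O)[C@H](C)[C@H]3C)cc2OC)cc1OC
F2 | step 8 | (1S,2R)-1-ArL-2-methylbutane-1,4-diol | COc1ccc([C@@H](O[Si](C(C)C)(C(C)C)C(C)C)[C@@H](C)Oc2ccc([C@@H](O)[C@H](C)CCO)cc2OC)cc1OC
F3 | step 8 | (4R,5S)-5-ArL-4-methyloxolan-2-one | COc1ccc([C@@H](O[Si](C(C)C)(C(C)C)C(C)C)[C@@H](C)Oc2ccc([C@H]3OC(=O)C[C@H]3C)cc2OC)cc1OC
F4 | step 8 | (3R,4R,5S)-5-ArL-3,4-dimethyloxolan-2-one | COc1ccc([C@@H](O[Si](C(C)C)(C(C)C)C(C)C)[C@@H](C)Oc2ccc([C@H]3OC(=O)[C@H](C)[C@H]3C)cc2OC)cc1OC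
F0 | step 15 | none | none
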